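**Retrosynthetic overview**

Rings: A = phenol ring whose ether O is para to its CH2; B = 1,3-linked ring; C = 1,4-linked ring; D = phenol ring whose OH is para to its CH2.
- Feature used: B and C are joined by a two-carbon bridge (B–CH2–CH2–C), and the ring-C carbon para to that bridge carries the ether oxygen to ring D. A macrocycle with a one-carbon B–C(=X)–C bridge can therefore be closed at the C–O–D ether by carbonyl-activated SNAr (X = O) and then homologated by a 1,2-shift of the para-oxygenated ring C (X = CH2).
- Target ⇐ O-demethylation and carbonyl removal ⇐ 20-membered bridge ketone ⇐ iodine(III) aryl-shift ring expansion ⇐ 19-membered 1,1-diarylethene ⇐ methylenation of the 19-membered diaryl ketone.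
- 19-membered ketone ⇐ SNAr macroetherification (C–O–D bond) of a seco phenol/4-fluorophenyl ketone ⇐ Weinreb amide + aryl Grignard ⇐ seco ester.
- Seco ester ⇐ Wittig/hydrogenation (A–CH2CH2–D bridge) ⇐ A–O–B diaryl ether aldehyde (SNAr) + ring-D phosphonium salt.
- Ring order: the four benzene rings are purchased; the 19-membered macrocycle is closed in step 7 and expanded to the 20-membered ring in step 9.

Key step: step 9

Remark on the chemistry: the target SMILES contains no stereocentre and the macrocycle is taken as conformationally mobile, so the compound is achiral and no stereocontrol is needed. The C=C geometry of 7 and the C=N geometry of 16 are inconsequential.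

**Route**

Step 1
Reactants: 1 4-fluoro-3-methoxybenzaldehyde; 2 methyl 3-hydroxybenzoate
Product: 3 methyl 3-(4-formyl-2-methoxyphenoxy)benzoate
Conditions: K2CO3, dry DMF, 120 °C
Reagents that add atoms: none
Why: Nucleophilic aromatic substitution (SNAr), in which the para-formyl group activates the C–F bond towards the phenoxide of 2 while the methyl ester and aldehyde are inert to carbonate in dry DMF.

Step 2
Reactants: 4 [3-(benzyloxy)-4-methoxyphenyl]methanol
Product: 5 [3-(benzyloxy)-4-methoxybenzyl]triphenylphosphonium bromide
Conditions: PPh3·HBr, MeCN, reflux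
Reagents that add atoms: triphenylphosphine hydrobromide, Br.c1ccc(cc1)P(c1ccccc1)c1ccccc1
Why: Acid-promoted phosphonium salt formation from an electron-rich benzylic alcohol (substitution via the stabilised benzylic cation), conditions under which the benzyl ether should survive.

Step 3
Reactants: 3 methyl 3-(4-formyl-2-methoxyphenoxy)benzoate; 5 [3-(benzyloxy)-4-methoxybenzyl]triphenylphosphonium bromide
Product: 7 methyl 3-{4-[2-(3-benzyloxy-4-methoxyphenyl)ethenyl]-2-methoxyphenoxy}benzoate (E/Z mixture), via phosphonium ylide 6 (not isolated)
Conditions: K2CO3, 18-crown-6 (cat.), CH2Cl2, reflux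
Reagents that add atoms: none
Why: Wittig olefination with a semi-stabilised benzylic ylide generated by carbonate/crown ether, mild enough to spare the methyl ester; the alkene geometry is irrelevant because the double bond is hydrogenated next.

Step 4
Reactants: 7 methyl 3-{4-[2-(3-benzyloxy-4-methoxyphenyl)ethenyl]-2-methoxyphenoxy}benzoate
Product: 8 methyl 3-{4-[2-(3-hydroxy-4-methoxyphenyl)ethyl]-2-methoxyphenoxy}benzoate
Conditions: H2 (1 atm), 10% Pd/C, EtOAc–MeOH, rt
Reagents that add atoms: none
Why: Catalytic hydrogenation saturates the stilbene and hydrogenolyses the benzyl ether in one operation, while diaryl ethers, aryl methyl ethers and the benzoate are inert.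

Step 5
Reactants: 8 methyl 3-{4-[2-(3-hydroxy-4-methoxyphenyl)ethyl]-2-methoxyphenoxy}benzoate
Product: 9 3-{4-[2-(3-hydroxy-4-methoxyphenyl)ethyl]-2-methoxyphenoxy}-N-methoxy-N-methylbenzamide
Conditions: MeNH(OMe)·HCl (1.5 equiv), i-PrMgCl (4.2 equiv), THF, −20 → 0 °C; 1 M HCl quench
Reagents that add atoms: N,O-dimethylhydroxylamine hydrochloride, CNOC.Cl
Why: Direct ester-to-Weinreb-amide aminolysis by the chloromagnesium amide of N,O-dimethylhydroxylamine, with one extra equivalent of i-PrMgCl masking the phenol as its magnesium phenoxide.

Step 6
Reactants: 9 3-{4-[2-(3-hydroxy-4-methoxyphenyl)ethyl]-2-methoxyphenoxy}-N-methoxy-N-methylbenzamide; 10 4-fluorophenylmagnesium bromide (commercial solution in THF)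
Product: 11 (4-fluorophenyl)(3-{4-[2-(3-hydroxy-4-methoxyphenyl)ethyl]-2-methoxyphenoxy}phenyl)methanone
Conditions: 10 (3 equiv), THF, 0 °C → rt; 1 M HCl quench
Reagents that add atoms: none
Why: Weinreb ketone synthesis, in which the first equivalent of Grignard reagent deprotonates the phenol and the second adds once to give a chelated tetrahedral intermediate that releases the diaryl ketone only on acidic work-up.

Step 7
Reactants: 11 (4-fluorophenyl)(3-{4-[2-(3-hydroxy-4-methoxyphenyl)ethyl]-2-methoxyphenoxy}phenyl)methanone
Product: 12 19-membered macrocyclic diaryl ketone (B–CO–C bridge; ring C para-linked to ring D through the new ether oxygen)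
Conditions: Cs2CO3, DMSO, 120–130 °C, syringe-pump addition of 11 (final concentration about 3 mM)
Reagents that add atoms: none
Why: Intramolecular SNAr macroetherification in which the para-carbonyl group activates the ring-C fluoride towards the ring-D phenoxide and pseudo-high dilution favours the 19-membered ring over oligomers, as in the preparation of cyclic aryl ether ketones.

Step 8
Reactants: 12 19-membered macrocyclic diaryl ketone
Product: 13 19-membered macrocyclic 1,1-diarylethene (exocyclic C=CH2 between rings B and C)
Conditions: Ph3PCH3Br, KOt-Bu, THF, 0 °C → reflux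
Reagents that add atoms: methyltriphenylphosphonium bromide, C[P+](c1ccccc1)(c1ccccc1)c1ccccc1.[Br-]
Why: Wittig methylenation of a non-enolisable diaryl ketone, the standard conversion of benzophenones into 1,1-diarylethenes.

Step 9
Reactants: 13 19-membered macrocyclic 1,1-diarylethene
Product: 15 20-membered macrocyclic deoxybenzoin (B–CO–CH2–C bridge), via dimethyl ketal 14 (not isolated)
Conditions: PhI(OH)OTs (1.1 equiv), MeOH–H2O 95:5 with CH2Cl2 co-solvent, 0 °C → rt; then 1 M HCl, THF, rt
Reagents that add atoms: water, O (carbonyl oxygen of 15); methanol, CO (the two methoxy groups of ketal 14 only)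
Why: The electrophilic iodine(III) centre adds to the terminal CH2 of the 1,1-diarylethene and methanol traps the doubly benzylic cation; the β-methoxyalkyl(phenyl)iodane then expels iodobenzene with a 1,2-shift of ring C through a phenonium ion, forming the ring-C aryl–CH2 bond and leaving a methoxy-stabilised cation that is captured as ketal 14 and hydrolysed to ketone 15. The closest known reaction type is the hydroxy(tosyloxy)iodobenzene-mediated oxidative rearrangement of 1,1-diarylethenes to deoxybenzoins, together with the analogous aryl-shift ring expansion of exocyclic methylene benzocycloalkanes. The 20-membered ring is not closed end to end: it arises from the 19-membered ring by ring expansion, with the ring-C ipso carbon bridging the two alkene carbons in a three-membered phenonium transition structure, so no macrocyclisation entropy is paid. No stereocentre is formed. The step needs aryl migration in preference to simple 1,2-dimethoxylation and attack at the alkene in preference to the arenes: the para-aryloxy ring C is a better ipso donor than the meta-aryloxy ring B, the 1,1-diaryl alkene is the most nucleophilic site of 13 towards iodine(III) in methanol, and any share of ring-B migration would give the isomeric bridge ketone, which step 10 reduces to the same CH2CH2 bridge.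

Step 10
Reactants: 15 20-membered macrocyclic deoxybenzoin
Product: 17 20-membered macrocyclic bis(bibenzyl) dimethyl ether, via hydrazone 16 (not isolated)
Conditions: N2H4·H2O, KOH, diethylene glycol, 130 °C then 195 °C (Huang-Minlon)
Reagents that add atoms: hydrazine hydrate, NN.O (nitrogen only in hydrazone 16; none remains in 17)
Why: Wolff–Kishner reduction via hydrazone 16 removes the bridge carbonyl without generating a benzylic cation next to the electron-rich rings; diaryl ethers tolerate hot KOH and any adventitious O-demethylation would be immaterial because step 11 removes both methyl groups.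

Step 11
Reactants: 17 20-membered macrocyclic bis(bibenzyl) dimethyl ether
Product: 18 target macrocyclic bis(bibenzyl) diphenol (CNP0329842.0)
Conditions: BBr3 (excess), CH2Cl2, −78 °C → rt; then H2O
Reagents that add atoms: none
Why: Lewis-acid cleavage of aryl methyl ethers with BBr3, which should demethylate both guaiacol-type ethers while leaving the two diaryl ether bonds intact.

**Compound list**

1 | 4-fluoro-3-methoxybenzaldehyde | COc1cc(C=O)ccc1F | starting material
2 | methyl 3-hydroxybenzoate | COC(=O)c1cccc(O)c1 | starting material
3 | methyl 3-(4-formyl-2-methoxyphenoxy)benzoate | COC(=O)c1cccc(Oc2ccc(C=O)cc2OC)c1 | intermediate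
4 | [3-(benzyloxy)-4-methoxyphenyl]methanol | COc1ccc(CO)cc1OCc1ccccc1 | starting material
5 | [3-(benzyloxy)-4-methoxybenzyl]triphenylphosphonium bromide | COc1ccc(C[P+](c2ccccc2)(c2ccccc2)c2ccccc2)cc1OCc1ccccc1.[Br-] | intermediate
6 | [3-(benzyloxy)-4-methoxybenzylidene]triphenylphosphorane (ylide) | COc1ccc(C=P(c2ccccc2)(c2ccccc2)c2ccccc2)cc1OCc1ccccc1 | intermediate (not isolated)
7 | methyl 3-{4-[2-(3-benzyloxy-4-methoxyphenyl)ethenyl]-2-methoxyphenoxy}benzoate, E/Z mixture | COC(=O)c1cccc(Oc2ccc(C=Cc3ccc(OC)c(OCc4ccccc4)c3)cc2OC)c1 | intermediate
8 | methyl 3-{4-[2-(3-hydroxy-4-methoxyphenyl)ethyl]-2-methoxyphenoxy}benzoate | COC(=O)c1cccc(Oc2ccc(CCc3ccc(OC)c(O)c3)cc2OC)c1 | intermediate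
9 | 3-{4-[2-(3-hydroxy-4-methoxyphenyl)ethyl]-2-methoxyphenoxy}-N-methoxy-N-methylbenzamide | CON(C)C(=O)c1cccc(Oc2ccc(CCc3ccc(OC)c(O)c3)cc2OC)c1 | intermediate
10 | 4-fluorophenylmagnesium bromide | Fc1ccc([Mg]Br)cc1 | starting material
11 | (4-fluorophenyl)(3-{4-[2-(3-hydroxy-4-methoxyphenyl)ethyl]-2-methoxyphenoxy}phenyl)methanone | O=C(c1ccc(F)cc1)c1cccc(Oc2ccc(CCc3ccc(OC)c(O)c3)cc2OC)c1 | intermediate
12 | 19-membered macrocyclic diaryl ketone (rings B and C joined by C=O; rings A and D methoxylated) | O=C1c2cccc(c2)Oc2ccc(cc2OC)CCc2ccc(OC)c(c2)Oc2ccc1cc2 | intermediate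
13 | 19-membered macrocyclic 1,1-diarylethene (rings B and C joined by C=CH2) | C=C1c2cccc(c2)Oc2ccc(cc2OC)CCc2ccc(OC)c(c2)Oc2ccc1cc2 | intermediate
14 | dimethyl ketal of the 20-membered bridge ketone | COC1(OC)Cc2ccc(cc2)Oc2cc(ccc2OC)CCc2ccc(c(OC)c2)Oc2cccc1c2 | intermediate (not isolated)
15 | 20-membered macrocyclic deoxybenzoin (C=O on ring B, CH2 on ring C) | O=C1Cc2ccc(cc2)Oc2cc(ccc2OC)CCc2ccc(c(OC)c2)Oc2cccc1c2 | intermediate
16 | hydrazone of 15 (C=N geometry unassigned) | NN=C1Cc2ccc(cc2)Oc2cc(ccc2OC)CCc2ccc(c(OC)c2)Oc2cccc1c2 | intermediate (not isolated)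
17 | 20-membered macrocyclic bis(bibenzyl) dimethyl ether | COc1cc2ccc1Oc1cccc(c1)CCc1ccc(cc1)Oc1cc(ccc1OC)CC2 | intermediate
18 | macrocyclic bis(bibenzyl) diphenol CNP0329842.0 (achiral) | Oc1cc2ccc1Oc1cccc(c1)CCc1ccc(cc1)Oc1cc(ccc1O)CC2 | target

**Step count and risk**

Total step count: 11. Longest linear sequence: 10 steps (steps 1 and 3–11 from 1 or 2; equally steps 2–11 from 4).

Steps most likely to fail:

Step 9 (key ring expansion). Methanol may capture the iodonium adduct without aryl migration (net 1,2-dimethoxylation), or the iodine(III) reagent may oxidise the electron-rich rings A and D or functionalise the CH2 of the product ketone. The fallback sets out from 13 and moves the aryl shift to the alcohol oxidation level. Anti-Markovnikov hydroboration–oxidation (BH3·THF, then NaOH/H2O2) should give the racemic 2,2-diarylethanol macrocycle F1. Heating F1 with P2O5 in toluene should bring about a dehydrative Wagner–Meerwein 1,2-aryl shift, the classical 9-fluorenylmethanol-to-phenanthrene type of ring expansion, to give the ring-expanded 20-membered macrocyclic stilbene F2 of either geometry. Hydrogenation (H2, Pd/C, EtOAc) of F2 returns to the route at 17, bypassing 15 and step 10.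

Step 7 (macrocyclisation). Intermolecular SNAr leading to oligomers may outrun ring closure, or displacement by the hindered guaiacol-type phenoxide may be sluggish. The fallback sets out from 9 and replaces SNAr by copper-catalysed C–O coupling. 4-Bromophenylmagnesium chloride F3, generated in the flask from 1-bromo-4-iodobenzene by iodine–magnesium exchange with i-PrMgCl at −20 °C, is added in place of 10 to give the seco 4-bromophenyl ketone F4. Intramolecular Ullmann etherification of F4 (CuI, N,N-dimethylglycine, Cs2CO3, dioxane, 100 °C, high dilution) returns to the route at 12.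

Step 8 (methylenation). The ylide may fail to add to the conjugated diaryl carbonyl held in the macrocycle, leaving ketone unchanged. The fallback sets out from 12: addition of MeMgBr (THF, 0 °C) should give the racemic tertiary methyl carbinol F5, and acid-catalysed E1 dehydration (cat. TsOH, toluene, 80 °C), for which only one alkene is possible, returns to the route at 13.

**Further compounds**

F1 | step 9 | racemic 19-membered macrocyclic 2,2-diarylethanol (CH(CH2OH) between rings B and C) | OCC1c2cccc(c2)Oc2ccc(cc2OC)CCc2ccc(OC)c(c2)Oc2ccc1cc2
F2 | step 9 | 20-membered macrocyclic stilbene dimethyl ether (B–CH=CH–C, geometry unassigned) | COc1cc2ccc1Oc1cccc(c1)C=Cc1ccc(cc1)Oc1cc(ccc1OC)CC2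
F3 | step 7 | 4-bromophenylmagnesium chloride | Brc1ccc([Mg]Cl)cc1
F4 | step 7 | (4-bromophenyl)(3-{4-[2-(3-hydroxy-4-methoxyphenyl)ethyl]-2-methoxyphenoxy}phenyl)methanone | O=C(c1ccc(Br)cc1)c1cccc(Oc2ccc(CCc3ccc(OC)c(O)c3)cc2OC)c1
F5 | step 8 | racemic 19-membered macrocyclic tertiary methyl carbinol (C(OH)(CH3) between rings B and C) | CC1(O)c2cccc(c2)Oc2ccc(cc2OC)CCc2ccc(OC)c(c2)Oc2ccc1cc2
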